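**Retrosynthetic overview**
1. Ring: the butenolide is the only ring and is made last. A 3-alkylfuran follows the presumed biogenetic line: singlet-oxygen [4+2] endoperoxide → γ-hydroxybutenolide (manoalide oxidation level) → reduction → relactonisation, in one flask on the unprotected tetraene diol.
2. C7–C24: the (6E)-ene-1,5-diol ⇒ homopropargylic alcohol + CH2O (alkoxide-directed titanium coupling, syn addition of H and C).
3. C4–C5 and the only stereocentre (4R) ⇒ furan-3-carbaldehyde + a C7-substituted allenylboronate under a chiral phosphoric acid.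
4. Allenylboronate ⇒ propargylic carbonate ⇒ propyne + (E,E)-farnesyl bromide + CH2O (C8–C9 and C5–C6 made in one flask).

Assumption: (2E,6E)-farnesyl bromide is bought as the pure E,E isomer. If it were made from farnesol with PBr3, the route would be one step longer.

Locants (manoalide numbering): C1 lactone C=O, C2 α-CH, C3 β-C, C25 OCH2, C4 carbinol, C5 CH2, C6=C7 alkene, C24 the CH2OH on C7, C8 and C9 the next two CH2 groups.

**Step 1**
Reactants: 1 propyne; 2 (2E,6E)-farnesyl bromide
Product: 6 methyl (6E,10E)-7,11,15-trimethylhexadeca-6,10,14-trien-2-yn-1-yl carbonate, via 1,3-dilithiopropyne 3 (not isolated), via lithium acetylide 4 (not isolated), via lithium alkoxide 5 (not isolated)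
Conditions: 1 (1.3 equiv), n-BuLi (2.6 equiv), TMEDA, Et2O–hexane, −78 °C → rt; 2 (1.0 equiv), THF, −78 → 0 °C; (CH2O)n, 0 °C → rt; ClCO2Me, 0 °C
Reagents that add atoms: formaldehyde (from paraformaldehyde), C=O; methyl chloroformate, COC(=O)Cl
Why: This is a dianion alkylation followed by acetylide hydroxymethylation and O-acylation, in which 3 is attacked by the primary allylic bromide only at its more basic sp3 carbon (SN2, no allylic transposition, both E alkenes kept), forming C8–C9 and leaving acetylide 4 free to add to formaldehyde (C5–C6) before alkoxide 5 is capped as the carbonate.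

**Step 2**
Reactants: 6 methyl (6E,10E)-7,11,15-trimethylhexadeca-6,10,14-trien-2-yn-1-yl carbonate
Product: 7 4,4,5,5-tetramethyl-2-[(6E,10E)-7,11,15-trimethylhexadeca-1,2,6,10,14-pentaen-3-yl]-1,3,2-dioxaborolane
Conditions: CuOt-Bu (5 mol %), Xantphos (5 mol %), B2pin2 (1.5 equiv), THF, 50 °C
Reagents that add atoms: bis(pinacolato)diboron, CC1(C)OB(OC1(C)C)B1OC(C)(C)C(C)(C)O1
Why: This is a copper-catalysed γ-selective (SN2′) borylation of a propargylic carbonate, in which a Cu–Bpin species adds across the alkyne and the carbonate leaves as CO2 and methoxide, putting boron on the alkyl-bearing carbon C7 of a terminal allene without touching the isolated trisubstituted alkenes.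

**Step 3**
Reactants: 7 4,4,5,5-tetramethyl-2-[(6E,10E)-7,11,15-trimethylhexadeca-1,2,6,10,14-pentaen-3-yl]-1,3,2-dioxaborolane; 8 furan-3-carbaldehyde
Product: 10 (1R,7E,11E)-1-(furan-3-yl)-8,12,16-trimethylheptadeca-7,11,15-trien-3-yn-1-ol, via pinacol borate 9 (not isolated)
Conditions: (R)-TRIP [(R)-3,3′-bis(2,4,6-triisopropylphenyl)-1,1′-binaphthyl-2,2′-diyl hydrogen phosphate] (10 mol %), 4 Å MS, toluene, −20 → 0 °C, 48 h; aq. NaHCO3
Reagents that add atoms: none
Why: This is a chiral phosphoric acid-catalysed allenylboration (carbonyl propargylation) through a closed six-membered SE2′ transition state, in which the (R)-acid hydrogen-bonds to a boronate oxygen and to the formyl H and exposes the Re face of 8, so that C4 is set as R, C4–C5 is formed at the allene CH2, and the alkyne appears between C6 and C7.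

**Step 4**
Reactants: 10 (1R,7E,11E)-1-(furan-3-yl)-8,12,16-trimethylheptadeca-7,11,15-trien-3-yn-1-ol
Product: 13 (1R,3E,7E,11E)-1-(furan-3-yl)-4-(hydroxymethyl)-8,12,16-trimethylheptadeca-3,7,11,15-tetraen-1-ol, via titanacyclopropene 11 (not isolated), via oxatitanacyclopentene 12 (not isolated)
Conditions: n-BuLi (1.0 equiv), toluene–Et2O, −78 °C; ClTi(Oi-Pr)3 (1.5 equiv), c-C5H9MgCl (3.0 equiv), −78 → −30 °C, 2 h; CH2O (monomer in THF, 5 equiv), −78 → 0 °C; sat. aq. NH4Cl
Reagents that add atoms: formaldehyde, C=O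
Why: Proposed new method: the lithium alkoxide of 10 is exchanged onto titanium, the two cyclopentyl groups collapse by β-hydride abstraction to a divalent titanium alkene complex that hands the metal to the tethered alkyne (bicyclic 11), formaldehyde inserts into the unconstrained distal C7–Ti bond (12), and protonolysis of C6–Ti delivers H and CH2OH syn, so that C8 ends cis to C5 (6E) and C4 is untouched; the closest known reaction type is the alkoxide-directed titanium-mediated reductive cross-coupling of homopropargylic alcohols with higher aldehydes to (E)-ene-1,5-diols, and formaldehyde is the untested partner.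

**Step 5** (key step)
Reactants: 13 (1R,3E,7E,11E)-1-(furan-3-yl)-4-(hydroxymethyl)-8,12,16-trimethylheptadeca-3,7,11,15-tetraen-1-ol
Product: 17 hippolide C, via furan endoperoxide 14 (not isolated), via γ-hydroxybutenolide 15 (not isolated), via sodium hydroxy enoate 16 (not isolated)
Conditions: O2, tetraphenylporphyrin (1 mol %), i-Pr2NEt (10 equiv), CH2Cl2, hν (visible), −78 °C, stopped at full furan consumption; Ar purge; NaBH4 (4 equiv), EtOH, −78 → 0 °C; 1 M HCl to pH 3, 0 °C → rt
Reagents that add atoms: dioxygen, O=O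
Why: Proposed new method: at −78 °C the furan takes up singlet oxygen by [4+2] cycloaddition much faster than the four trisubstituted alkenes undergo the ene reaction, the hindered amine removes the bridgehead H remote from the C3 side chain (Kornblum–DeLaMare-type fragmentation) so that only this carbon becomes the C1 carbonyl of 15, borohydride reduces the C25 aldehyde of the ring-opened formyl acrylate to carboxylate 16 (which cannot be over-reduced and keeps CO2Na cis to C25H2OH), and acid closes the lactone without touching C4 or any alkene; the closest known reaction types are the base-directed photooxygenation of 3-alkylfurans bearing a free carbinol to γ-hydroxybutenolides and the separate borohydride reduction of γ-hydroxybutenolides to butenolides, here merged in one flask on an unprotected, undirected tetraene diol.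

**Compound list**
1 | propyne | CC#C | starting material
2 | (2E,6E)-farnesyl bromide, (2E,6E)-1-bromo-3,7,11-trimethyldodeca-2,6,10-triene | CC(C)=CCC/C(C)=C/CC/C(C)=C/CBr | starting material
3 | 1,3-dilithiopropyne | [Li]CC#C[Li] | intermediate
4 | lithium acetylide of (5E,9E)-6,10,14-trimethylpentadeca-5,9,13-trien-1-yne | CC(C)=CCC/C(C)=C/CC/C(C)=C/CCC#C[Li] | intermediate
5 | lithium (6E,10E)-7,11,15-trimethylhexadeca-6,10,14-trien-2-yn-1-olate | CC(C)=CCC/C(C)=C/CC/C(C)=C/CCC#CCO[Li] | intermediate
6 | methyl (6E,10E)-7,11,15-trimethylhexadeca-6,10,14-trien-2-yn-1-yl carbonate | CC(C)=CCC/C(C)=C/CC/C(C)=C/CCC#CCOC(=O)OC | intermediate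
7 | 4,4,5,5-tetramethyl-2-[(6E,10E)-7,11,15-trimethylhexadeca-1,2,6,10,14-pentaen-3-yl]-1,3,2-dioxaborolane | CC(C)=CCC/C(C)=C/CC/C(C)=C/CCC(=C=C)B1OC(C)(C)C(C)(C)O1 | intermediate
8 | furan-3-carbaldehyde | O=Cc1ccoc1 | starting material
9 | pinacol borate (O-Bpin ether) of 10 | CC(C)=CCC/C(C)=C/CC/C(C)=C/CCC#CC[C@@H](OB1OC(C)(C)C(C)(C)O1)c1ccoc1 | intermediate
10 | (1R,7E,11E)-1-(furan-3-yl)-8,12,16-trimethylheptadeca-7,11,15-trien-3-yn-1-ol | CC(C)=CCC/C(C)=C/CC/C(C)=C/CCC#CC[C@@H](O)c1ccoc1 | intermediate
11 | alkoxide-tethered bicyclic titanacyclopropene (Ti on C6, C7, O–C4, Oi-Pr) | CC(C)=CCC/C(C)=C/CC/C(C)=C/CCC1=C2C[C@H](c3ccoc3)O[Ti]12OC(C)C | intermediate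
12 | fused oxatitanacyclopentene (Ti on C6, O–C24, O–C4, Oi-Pr) | CC(C)=CCC/C(C)=C/CC/C(C)=C/CCC1=C2C[C@H](c3ccoc3)O[Ti]2(OC(C)C)OC1 | intermediate
13 | (1R,3E,7E,11E)-1-(furan-3-yl)-4-(hydroxymethyl)-8,12,16-trimethylheptadeca-3,7,11,15-tetraen-1-ol | CC(C)=CCC/C(C)=C/CC/C(C)=C/CC/C(=C\C[C@@H](O)c1ccoc1)CO | intermediate
14 | 2,3,7-trioxabicyclo[2.2.1]hept-5-ene (furan endoperoxide) carrying the side chain at C5, bridgehead isomers | CC(C)=CCC/C(C)=C/CC/C(C)=C/CC/C(=C\C[C@@H](O)C1=CC2OOC1O2)CO | intermediate
15 | 5-hydroxy-4-[(1R,3E,7E,11E)-1-hydroxy-4-(hydroxymethyl)-8,12,16-trimethylheptadeca-3,7,11,15-tetraen-1-yl]furan-2(5H)-one, C25 epimers | CC(C)=CCC/C(C)=C/CC/C(C)=C/CC/C(=C\C[C@@H](O)C1=CC(=O)OC1O)CO | intermediate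
16 | sodium (2E,4R,6E,10E,14E)-4-hydroxy-3,7-bis(hydroxymethyl)-11,15,19-trimethylicosa-2,6,10,14,18-pentaenoate | CC(C)=CCC/C(C)=C/CC/C(C)=C/CC/C(=C\C[C@@H](O)/C(CO)=C/C(=O)[O-])CO.[Na+] | intermediate
17 | hippolide C, 4-[(1R,3E,7E,11E)-1-hydroxy-4-(hydroxymethyl)-8,12,16-trimethylheptadeca-3,7,11,15-tetraen-1-yl]furan-2(5H)-one | CC(C)=CCC/C(C)=C/CC/C(C)=C/CC/C(=C\C[C@@H](O)C1=CC(=O)OC1)CO | target

**Count**
Total steps: 5. Longest linear sequence: 5 (1/2 → 6 → 7 → 10 → 13 → 17; 8 enters in step 3).

**The three steps most likely to fail**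

Step 5 is the most likely to fail. The risks are ene oxidation of the chain alkenes, fragmentation of 14 in the wrong direction, and conjugate over-reduction.
- The fallback moves regiocontrol from the base to silicon and splits the cascade. It sets out from 8 (and uses 7 again) and comes back at 15.
- 8 is masked in the flask as its lithium morpholide adduct, lithiated at the furan carbon remote from the formyl group with s-BuLi, and silylated with Me3SiCl to give 5-(trimethylsilyl)furan-3-carbaldehyde F1.
- F1 takes the place of 8 in step 3 and gives the silylated alkynol F2. Step 4 then gives the silylated furan diol F3.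
- The silylfuran is more electron-rich, so it outruns the alkenes by a wider margin and needs no amine.
- Its endoperoxide collapses by silyl migration to oxygen, so the silicon-bearing carbon alone becomes C1. Mild hydrolysis gives 15.
- 15 is isolated, reduced separately with NaBH4 and acidified to 17.

Step 4 is second. The risks are that formaldehyde oligomerises or inserts poorly, or that the C7/C6 selectivity is low.
- The fallback installs C24 first and makes C7–C8 by cross-coupling. It sets out from 8 and 2 and comes back at 13.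
- 8 reacts with commercial allenylboronic acid pinacol ester under (R)-TRIP to give (1R)-1-(furan-3-yl)but-3-yn-1-ol F4.
- The dianion of F4 (2 n-BuLi) adds to (CH2O)n to give (5R)-5-(furan-3-yl)pent-2-yne-1,5-diol F5.
- Propargylic-hydroxyl-directed trans-hydrostannation ([Cp*RuCl]4, Bu3SnH) places tin on C7, cis to C5, and gives the (Z)-2-stannyl ene diol F6.
- I2 converts F6 with retention into the (Z)-2-iodo ene diol F7.
- In parallel, 2 is homologated by deborylative alkylation of CH2(Bpin)2 with NaOt-Bu to give homofarnesyl pinacol boronate F8.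
- A B-alkyl Suzuki coupling of F7 and F8 (Pd(OAc)2, RuPhos, K3PO4, toluene–water, 80 °C) gives 13 with the 6E geometry fixed by the iodide.

Step 3 is third. The risk is that the C7-substituted allenylboronate is too slow or gives low ee under Brønsted acid catalysis.
- The fallback changes the nucleophile from a boron reagent to an allenylcopper. It sets out from 4 and comes back at 10, and it skips 5, 6 and 7.
- 4 is trapped with ClCH2Bpin, and the ate complex undergoes a 1,2-shift to the propargyl pinacol boronate F9.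
- Catalytic boron-to-copper exchange (Cu(O2CCHMe2)2, LiOt-Bu, MeO-BIBOP, THF, −30 °C) gives a C7-substituted allenylcopper that adds to 8 through its CH2 terminus.
- The ligand antipode that delivers 4R is fixed in a test run by Mosher analysis.

**Further compounds**
F1 | step 5 | 5-(trimethylsilyl)furan-3-carbaldehyde | C[Si](C)(C)c1cc(C=O)co1
F2 | step 5 | silylated alkynol, (1R,7E,11E)-8,12,16-trimethyl-1-[5-(trimethylsilyl)furan-3-yl]heptadeca-7,11,15-trien-3-yn-1-ol | CC(C)=CCC/C(C)=C/CC/C(C)=C/CCC#CC[C@@H](O)c1coc([Si](C)(C)C)c1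
F3 | step 5 | silylated furan diol, (1R,3E,7E,11E)-4-(hydroxymethyl)-8,12,16-trimethyl-1-[5-(trimethylsilyl)furan-3-yl]heptadeca-3,7,11,15-tetraen-1-ol | CC(C)=CCC/C(C)=C/CC/C(C)=C/CC/C(=C\C[C@@H](O)c1coc([Si](C)(C)C)c1)CO
F4 | step 4 | (1R)-1-(furan-3-yl)but-3-yn-1-ol | C#CC[C@@H](O)c1ccoc1
F5 | step 4 | (5R)-5-(furan-3-yl)pent-2-yne-1,5-diol | OCC#CC[C@@H](O)c1ccoc1
F6 | step 4 | (Z)-2-stannyl ene diol, (2Z,5R)-5-(furan-3-yl)-2-(tributylstannyl)pent-2-ene-1,5-diol | OC/C([Sn](CCCC)(CCCC)CCCC)=C/C[C@@H](O)c1ccoc1
F7 | step 4 | (Z)-2-iodo ene diol, (2Z,5R)-5-(furan-3-yl)-2-iodopent-2-ene-1,5-diol | OC/C(I)=C/C[C@@H](O)c1ccoc1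
F8 | step 4 | homofarnesyl pinacol boronate, 4,4,5,5-tetramethyl-2-[(3E,7E)-4,8,12-trimethyltrideca-3,7,11-trien-1-yl]-1,3,2-dioxaborolane | CC(C)=CCC/C(C)=C/CC/C(C)=C/CCB1OC(C)(C)C(C)(C)O1
F9 | step 3 | propargyl pinacol boronate, 4,4,5,5-tetramethyl-2-[(6E,10E)-7,11,15-trimethylhexadeca-6,10,14-trien-2-yn-1-yl]-1,3,2-dioxaborolane | CC(C)=CCC/C(C)=C/CC/C(C)=C/CCC#CCB1OC(C)(C)C(C)(C)O1
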